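**Strategy.** Ring numbering: C1 quaternary carbinol, C2 its CH(OBz) neighbour, C3=C4, C5, C6 the CH(OH), C7 the exocyclic CH2. The cyclohexene is cut at C3–C4 and C1–C6. C7–C1–C2–C3 is an oxygenated acetoacetate, and C4–C5–C6 a glyceraldehyde-derived 2-alkoxymalondialdehyde equivalent. In one flask a 1,3-bis(silyl enol ether) of methyl 2-siloxyacetoacetate and (R)-2-(PMB-oxy)-3,3-dimethoxypropanal undergo a formal [3+3] annulation: acetal Mukaiyama alkylation at C3–C4, chelation-controlled aldol closure at C1–C6 setting C1 and C6, and loss of methanol giving the C3=C4 enone. The key step exploits the 1,3-dioxygenation pattern of the ring (C2–O/C7 across C1; C4 and C6 flanking C5–O).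

Key step: step 7

Remark: 1 (D-glyceraldehyde acetonide) and 6 are taken as purchasable. The C4 epimers of 9 and 10 converge in the elimination. PMB = 4-methoxybenzyl.

**Step 1**
Reactants: 1 (R)-2,2-dimethyl-1,3-dioxolane-4-carbaldehyde
Product: 2 (R)-3,3-dimethoxypropane-1,2-diol
Conditions: MeOH, TsOH·H2O (cat.), rt; Et3N quench
Reagents that add atoms: methanol, CO
Why: Acid-catalysed acetal exchange turns the aldehyde into its dimethyl acetal and methanolyses the isopropylidene ketal; the stereocenter is not involved.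

**Step 2**
Reactants: 2 (R)-3,3-dimethoxypropane-1,2-diol
Product: 3 (4R)-4-(dimethoxymethyl)-2-(4-methoxyphenyl)-1,3-dioxolane (both epimers at C2 of the dioxolane)
Conditions: 4-MeOC6H4CH(OMe)2, PPTS (cat.), CH2Cl2, rt
Reagents that add atoms: 4-methoxybenzaldehyde dimethyl acetal, COC(OC)c1ccc(OC)cc1
Why: Transacetalisation closes the five-membered p-methoxybenzylidene acetal of the 1,2-diol; the new acetal center is lost again in step 3.

**Step 3**
Reactants: 3 (4R)-4-(dimethoxymethyl)-2-(4-methoxyphenyl)-1,3-dioxolane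
Product: 4 (2R)-3,3-dimethoxy-2-[(4-methoxybenzyl)oxy]propan-1-ol
Conditions: i-Bu2AlH (DIBAL-H), CH2Cl2, −78 → 0 °C; aq. KNaC4H4O6
Reagents that add atoms: none
Why: Regioselective reductive acetal opening: the aluminium reagent binds the less hindered primary oxygen and delivers hydride to the acetal carbon, so the PMB ether stays on the secondary oxygen.

**Step 4**
Reactants: 4 (2R)-3,3-dimethoxy-2-[(4-methoxybenzyl)oxy]propan-1-ol
Product: 5 (2R)-3,3-dimethoxy-2-[(4-methoxybenzyl)oxy]propanal
Conditions: Dess–Martin periodinane, NaHCO3, CH2Cl2, 0 °C → rt; used at once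
Reagents that add atoms: none
Why: Dess–Martin oxidation of the primary alcohol under buffered conditions that should not epimerise the α-alkoxy aldehyde.

**Step 5**
Reactants: 6 methyl 3-[(trimethylsilyl)oxy]but-2-enoate (E/Z mixture)
Product: 7 methyl 3-oxo-2-[(trimethylsilyl)oxy]butanoate (racemic)
Conditions: mCPBA, NaHCO3, hexane/CH2Cl2, −15 °C → rt
Reagents that add atoms: 3-chloroperbenzoic acid, OOC(=O)c1cccc(Cl)c1
Why: Rubottom oxidation: epoxidation of the silyl enol ether and 1,4-silyl shift place a silyloxy group on the carbon between the two carbonyls; this center becomes sp2 again in step 6.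

**Step 6**
Reactants: 7 methyl 3-oxo-2-[(trimethylsilyl)oxy]butanoate
Product: 8 1-methoxy-1,2,3-tris[(trimethylsilyl)oxy]buta-1,3-diene
Conditions: TMSOTf (2.5 equiv), Et3N, Et2O, 0 °C → rt; filtered and concentrated under argon, used crude
Reagents that add atoms: trimethylsilyl trifluoromethanesulfonate, C[Si](C)(C)OS(=O)(=O)C(F)(F)F
Why: Double soft enolisation and O-silylation, first at the doubly activated CH and then at the vinylogous methyl group, should give the Chan-type 1,3-bis(silyl enol ether).

**Step 7**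
Reactants: 5 (2R)-3,3-dimethoxy-2-[(4-methoxybenzyl)oxy]propanal; 8 1-methoxy-1,2,3-tris[(trimethylsilyl)oxy]buta-1,3-diene
Product: 11 methyl (1S,5S,6S)-1,6-dihydroxy-5-[(4-methoxybenzyl)oxy]-2-oxocyclohex-3-ene-1-carboxylate, via open-chain enediol bis(silyl ether) 9 (not isolated), via β-methoxy ketone 10 (not isolated)
Conditions: TMSOTf (0.1 equiv), CH2Cl2, −78 °C; then TiCl4 (2.2 equiv), −78 → −20 °C; aq. NaHCO3
Reagents that add atoms: none
Why: TMSOTf should ionise only the dimethyl acetal of 5 at −78 °C, and the oxocarbenium ion is captured by the terminal CH2 of 8, its most nucleophilic carbon, forming C3–C4 and leaving enediol bis(silyl ether) 9 (Mukaiyama acetal aldol). TiCl4 then chelates the aldehyde oxygen with the C5 PMB ether and converts the enediol ether into a cyclic titanium enediolate whose C1 adds to C6 in a 6-(enolendo)-exo-trig aldol closure of the six-membered ring to give 10; on warming the C4 methoxy group is lost by β-elimination to the C3=C4 enone. The closest known reaction type is the Chan–Brownbridge formal [3+3] cyclisation of 1,3-bis(silyl enol ethers) with masked 1,3-dialdehydes, which here cannot continue to an arene because C1 is quaternary. C6: the O5–Ti–O6 chelate can only be attacked from the face that carries the tether, which gives the cis C5–O/C6–O relationship. C1: the enediolate holds O1 and O2 cis, so the ester is cis to C3 and sits axial in the chair transition state with the C5 ether equatorial (the other chair has a 1,3-diaxial ester/OPMB clash), which puts O1 cis to O6. The step needs acetal-before-aldehyde chemoselectivity, which the order of the two Lewis acids and the high nucleophilicity of the diene terminus should secure.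

**Step 8**
Reactants: 11 methyl (1S,5S,6S)-1,6-dihydroxy-5-[(4-methoxybenzyl)oxy]-2-oxocyclohex-3-ene-1-carboxylate
Product: 12 methyl (1R,2S,5S,6S)-1,2,6-trihydroxy-5-[(4-methoxybenzyl)oxy]cyclohex-3-ene-1-carboxylate
Conditions: Me4N[BH(OAc)3], MeCN/AcOH (1:1), −30 °C
Reagents that add atoms: none
Why: Evans–Saksena hydroxyl-directed 1,2-reduction: the borohydride exchanges onto the C6 (or C1) hydroxyl on the lower face and delivers hydride intramolecularly to C2, so the new C2–OH is 1,3-anti to C6–OH and trans to C1–OH; the ester is untouched.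

**Step 9**
Reactants: 12 methyl (1R,2S,5S,6S)-1,2,6-trihydroxy-5-[(4-methoxybenzyl)oxy]cyclohex-3-ene-1-carboxylate
Product: 13 methyl (1R,2S,5S,6S)-2-hydroxy-1,6-(isopropylidenedioxy)-5-[(4-methoxybenzyl)oxy]cyclohex-3-ene-1-carboxylate
Conditions: 2,2-dimethoxypropane, PPTS (cat.), acetone, rt
Reagents that add atoms: 2,2-dimethoxypropane, COC(C)(C)OC
Why: Acetonide formation under thermodynamic control: only O1/O6 form a cis-1,2-diol (O2 is trans to O1 and 1,3-anti to O6), so the cis-fused dioxolane should form selectively.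

**Step 10**
Reactants: 13 methyl (1R,2S,5S,6S)-2-hydroxy-1,6-(isopropylidenedioxy)-5-[(4-methoxybenzyl)oxy]cyclohex-3-ene-1-carboxylate
Product: 14 (1R,2S,5S,6S)-1-(hydroxymethyl)-1,6-(isopropylidenedioxy)-5-[(4-methoxybenzyl)oxy]cyclohex-3-en-2-ol
Conditions: LiAlH4, THF, 0 °C; aqueous NaOH work-up
Reagents that add atoms: none
Why: Hydride reduction of the ester to the primary alcohol C7; acetonide, PMB ether and the allylic alkene are inert to LiAlH4 at 0 °C.

**Step 11**
Reactants: 14 (1R,2S,5S,6S)-1-(hydroxymethyl)-1,6-(isopropylidenedioxy)-5-[(4-methoxybenzyl)oxy]cyclohex-3-en-2-ol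
Product: 15 (1R,2S,5S,6S)-1-(hydroxymethyl)-1,6-(isopropylidenedioxy)cyclohex-3-ene-2,5-diol
Conditions: DDQ, CH2Cl2/pH 7 phosphate buffer (10:1), 0 °C
Reagents that add atoms: none
Why: Oxidative PMB ether cleavage (hydride abstraction by DDQ, hydrolysis of the oxocarbenium ion); the neighbouring O6 is tied up in the acetonide, so no benzylidene acetal can form.

**Step 12**
Reactants: 15 (1R,2S,5S,6S)-1-(hydroxymethyl)-1,6-(isopropylidenedioxy)cyclohex-3-ene-2,5-diol
Product: 16 [(1R,2S,5S,6S)-2,5-bis(benzoyloxy)-1,6-(isopropylidenedioxy)cyclohex-3-en-1-yl]methyl benzoate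
Conditions: BzCl (4 equiv), pyridine, DMAP (cat.), CH2Cl2, 0 °C → rt
Reagents that add atoms: benzoyl chloride, O=C(Cl)c1ccccc1
Why: DMAP-catalysed acylation of the primary and the two allylic secondary hydroxyls; the two hydroxyls that must stay free are masked as the acetonide.

**Step 13**
Reactants: 16 [(1R,2S,5S,6S)-2,5-bis(benzoyloxy)-1,6-(isopropylidenedioxy)cyclohex-3-en-1-yl]methyl benzoate
Product: 17 [(1S,2S,5S,6S)-2,5-bis(benzoyloxy)-1,6-dihydroxycyclohex-3-en-1-yl]methyl benzoate (target)
Conditions: TFA/H2O (4:1), CH2Cl2, 0 °C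
Reagents that add atoms: none
Why: Acid-catalysed hydrolysis of the isopropylidene ketal frees the tertiary C1 and secondary C6 hydroxyls; benzoates tolerate cold aqueous acid, which also disfavours acyl migration.

**Compound list**
1 | (R)-2,2-dimethyl-1,3-dioxolane-4-carbaldehyde | O=C[C@H]1COC(C)(C)O1 | starting material
2 | (R)-3,3-dimethoxypropane-1,2-diol | COC(OC)[C@H](O)CO | intermediate
3 | (4R)-4-(dimethoxymethyl)-2-(4-methoxyphenyl)-1,3-dioxolane | COC(OC)[C@H]1COC(c2ccc(OC)cc2)O1 | intermediate
4 | (2R)-3,3-dimethoxy-2-[(4-methoxybenzyl)oxy]propan-1-ol | COC(OC)[C@H](OCc1ccc(OC)cc1)CO | intermediate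
5 | (2R)-3,3-dimethoxy-2-[(4-methoxybenzyl)oxy]propanal | COC(OC)[C@H](OCc1ccc(OC)cc1)C=O | intermediate
6 | methyl 3-[(trimethylsilyl)oxy]but-2-enoate | COC(=O)C=C(C)O[Si](C)(C)C | starting material
7 | methyl 3-oxo-2-[(trimethylsilyl)oxy]butanoate (racemic) | COC(=O)C(O[Si](C)(C)C)C(C)=O | intermediate
8 | 1-methoxy-1,2,3-tris[(trimethylsilyl)oxy]buta-1,3-diene | C=C(O[Si](C)(C)C)C(O[Si](C)(C)C)=C(OC)O[Si](C)(C)C | intermediate
9 | methyl (6S)-5-methoxy-6-[(4-methoxybenzyl)oxy]-7-oxo-2,3-bis[(trimethylsilyl)oxy]hept-2-enoate (C5 epimers; not isolated) | COC(=O)C(O[Si](C)(C)C)=C(O[Si](C)(C)C)CC(OC)[C@H](OCc1ccc(OC)cc1)C=O | intermediate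
10 | methyl (1S,5R,6S)-1,6-dihydroxy-4-methoxy-5-[(4-methoxybenzyl)oxy]-2-oxocyclohexane-1-carboxylate (C4 epimers; titanium alkoxide in the flask; not isolated) | COC(=O)[C@@]1(O)C(=O)CC(OC)[C@H](OCc2ccc(OC)cc2)[C@@H]1O | intermediate
11 | methyl (1S,5S,6S)-1,6-dihydroxy-5-[(4-methoxybenzyl)oxy]-2-oxocyclohex-3-ene-1-carboxylate | COC(=O)[C@@]1(O)C(=O)C=C[C@H](OCc2ccc(OC)cc2)[C@@H]1O | intermediate
12 | methyl (1R,2S,5S,6S)-1,2,6-trihydroxy-5-[(4-methoxybenzyl)oxy]cyclohex-3-ene-1-carboxylate | COC(=O)[C@@]1(O)[C@@H](O)C=C[C@H](OCc2ccc(OC)cc2)[C@@H]1O | intermediate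
13 | methyl (1R,2S,5S,6S)-2-hydroxy-1,6-(isopropylidenedioxy)-5-[(4-methoxybenzyl)oxy]cyclohex-3-ene-1-carboxylate | COC(=O)[C@@]1(O3)[C@@H](O)C=C[C@H](OCc2ccc(OC)cc2)[C@@H]1OC3(C)C | intermediate
14 | (1R,2S,5S,6S)-1-(hydroxymethyl)-1,6-(isopropylidenedioxy)-5-[(4-methoxybenzyl)oxy]cyclohex-3-en-2-ol | OC[C@@]1(O3)[C@@H](O)C=C[C@H](OCc2ccc(OC)cc2)[C@@H]1OC3(C)C | intermediate
15 | (1R,2S,5S,6S)-1-(hydroxymethyl)-1,6-(isopropylidenedioxy)cyclohex-3-ene-2,5-diol | OC[C@@]1(O3)[C@@H](O)C=C[C@H](O)[C@@H]1OC3(C)C | intermediate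
16 | [(1R,2S,5S,6S)-2,5-bis(benzoyloxy)-1,6-(isopropylidenedioxy)cyclohex-3-en-1-yl]methyl benzoate | O=C(OC[C@@]1(O3)[C@@H](OC(=O)c2ccccc2)C=C[C@H](OC(=O)c2ccccc2)[C@@H]1OC3(C)C)c1ccccc1 | intermediate
17 | [(1S,2S,5S,6S)-2,5-bis(benzoyloxy)-1,6-dihydroxycyclohex-3-en-1-yl]methyl benzoate | O=C(OC[C@@]1(O)[C@@H](OC(=O)c2ccccc2)C=C[C@H](OC(=O)c2ccccc2)[C@@H]1O)c1ccccc1 | target

**Step count.** Total: 13 steps. Longest linear sequence: 11 steps (steps 1–4, then 7–13).

**Steps most likely to fail**

Step 7. The diene terminus may add to the chelation-activated aldehyde instead of the oxocarbenium ion, which would exchange the roles of the two ends of 5 and erode enantiopurity. A silyl-triflate-catalysed, non-chelated ring closure may also compete and lower the facial selectivity at C6 and C1, and the PMB ether may be lost to TiCl4 on warming. The fallback reverses the order of the two bond formations and uses two separate known reactions; it sets out from 7 and 5 and comes back at 11. Compound 7 is mono-silylated (TMSCl, Et3N) to methyl 2,3-bis[(trimethylsilyl)oxy]but-2-enoate F1, which is nucleophilic only at C1. A BF3·OEt2-mediated Mukaiyama aldol of F1 with 5 at −78 °C (non-chelating, Felkin–Anh; the α-alkoxy acetal should not ionise under these conditions) makes C1–C6 first and should give methyl (2S,3S,4R)-2-acetyl-2,3-dihydroxy-5,5-dimethoxy-4-[(4-methoxybenzyl)oxy]pentanoate F2, from which a C1 epimer would be separated. Hydrolysis of the acetal (LiBF4, wet MeCN) to methyl (2S,3S,4R)-2-acetyl-2,3-dihydroxy-4-[(4-methoxybenzyl)oxy]-5-oxopentanoate F3, followed by pyrrolidinium acetate-catalysed intramolecular aldol condensation of the methyl ketone onto the aldehyde, closes C3=C4 and gives 11.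

Step 5. Epoxidation of the ester-conjugated enol ether may be slow, and the acid by-product may desilylate or over-oxidise the product. The fallback installs the oxygen by carbenoid O–H insertion instead of epoxidation; it sets out from methyl acetoacetate F4 (commercial; 6 is its silyl enol ether, which it replaces) and comes back at 8. Diazo transfer (4-acetamidobenzenesulfonyl azide, Et3N, MeCN) gives methyl 2-diazo-3-oxobutanoate F5. Rh2(OAc)4-catalysed O–H insertion into water (wet DME) gives methyl 2-hydroxy-3-oxobutanoate F6, which is taken into the conditions of step 6 with one more equivalent of TMSOTf/Et3N to give 8.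

Step 3. Chelation of aluminium by the neighbouring dimethyl acetal may direct hydride to the other acetal C–O bond (primary PMB ether), or the dimethyl acetal may be reduced. The fallback replaces the reductive opening with a protecting-group sequence; it sets out from 2 and comes back at 4. Selective silylation of the primary hydroxyl (TBSCl, imidazole) gives (2R)-3-[(tert-butyldimethylsilyl)oxy]-1,1-dimethoxypropan-2-ol F7. Williamson etherification (NaH, PMBCl, Bu4NI, DMF) gives tert-butyl{(2R)-3,3-dimethoxy-2-[(4-methoxybenzyl)oxy]propoxy}dimethylsilane F8, and Bu4NF in THF releases 4.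

**Further compounds**
F1 | step 7 | methyl 2,3-bis[(trimethylsilyl)oxy]but-2-enoate | COC(=O)C(O[Si](C)(C)C)=C(C)O[Si](C)(C)C
F2 | step 7 | methyl (2S,3S,4R)-2-acetyl-2,3-dihydroxy-5,5-dimethoxy-4-[(4-methoxybenzyl)oxy]pentanoate | COC(=O)[C@@](O)(C(C)=O)[C@@H](O)[C@@H](OCc1ccc(OC)cc1)C(OC)OC
F3 | step 7 | methyl (2S,3S,4R)-2-acetyl-2,3-dihydroxy-4-[(4-methoxybenzyl)oxy]-5-oxopentanoate | COC(=O)[C@@](O)(C(C)=O)[C@@H](O)[C@@H](OCc1ccc(OC)cc1)C=O
F4 | step 5 | methyl 3-oxobutanoate (methyl acetoacetate) | COC(=O)CC(C)=O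
F5 | step 5 | methyl 2-diazo-3-oxobutanoate | COC(=O)C(=[N+]=[N-])C(C)=O
F6 | step 5 | methyl 2-hydroxy-3-oxobutanoate (racemic) | COC(=O)C(O)C(C)=O
F7 | step 3 | (2R)-3-[(tert-butyldimethylsilyl)oxy]-1,1-dimethoxypropan-2-ol | COC(OC)[C@H](O)CO[Si](C)(C)C(C)(C)C
F8 | step 3 | tert-butyl{(2R)-3,3-dimethoxy-2-[(4-methoxybenzyl)oxy]propoxy}dimethylsilane | COC(OC)[C@H](OCc1ccc(OC)cc1)CO[Si](C)(C)C(C)(C)C
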